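The pyridine ring is opened at N1–C2 and N1–C8a to a 1,5-keto aldehyde, and this in turn at C4a–C4 and C3–C2, which releases ethylene. The feature used is the three-carbon bridge C4–C3–C2 that links C4a to N1 in the pyridine ring, so that C8a and C2 stand in a 1,5-relationship. One de Mayo photocycloaddition/retro-aldol of ethylene with a 2-(hydroxymethylene)cyclohexanone forms both C–C bonds. The precursor is the (R)-configured 4-aryl-4-(amidoethyl)-2-(hydroxymethylene)cyclohexanone, made from an enantioenriched cyclohexenone (asymmetric Robinson annulation) by conjugate reduction and formylation of the regiodefined enolate, which decides between C5 and C7.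

Key step: step 7

Assumption: which antipode of the proline-derived sulfonamide catalyst in step 5 leads to (S)-9 is settled by a trial run against the racemate (chiral HPLC, optical rotation); both antipodes are accessible from L- and D-proline, and the route is written for the one that gives (S)-9.

Step 1
Reactants: 1 2-(methylamino)ethanol
Product: 2 2-chloro-N-methylethan-1-amine hydrochloride
Conditions: SOCl2 (1.3 equiv), CHCl3, 0 °C to reflux
Reagents that add atoms: thionyl chloride, O=S(Cl)Cl
Why: Chlorodehydroxylation of the alcohol through its chlorosulfite (SN2 by chloride) is standard, and the amine is held as its hydrochloride as it forms, so it cannot alkylate itself.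

Step 2
Reactants: 2 2-chloro-N-methylethan-1-amine hydrochloride
Product: 3 N-(2-chloroethyl)-N-methylacetamide
Conditions: AcCl (1.05 equiv), Et3N (2.2 equiv), CH2Cl2, 0 °C
Reagents that add atoms: acetyl chloride, CC(Cl)=O
Why: N-Acylation of the liberated secondary amine by the acid chloride (amide formation) is far faster at 0 °C than closure of the 2-chloroethylamine to an aziridinium ion.

Step 3
Reactants: 4 (3,4-dimethoxyphenyl)acetonitrile; 3 N-(2-chloroethyl)-N-methylacetamide
Product: 5 rac-N-[3-cyano-3-(3,4-dimethoxyphenyl)propyl]-N-methylacetamide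
Conditions: 4 (1.2 equiv), NaN(SiMe3)2 (1.15 equiv), THF/DMPU, −78 °C; then 3 (1.0 equiv), NaI (10 mol %), −78 °C to rt
Reagents that add atoms: none
Why: SN2 C-alkylation of the preformed nitrile-stabilised benzylic carbanion by the primary chloride (iodide catalysis), with 4 in slight excess to limit dialkylation; the new stereocentre is racemic, which is harmless because it is planarised as an enamine in step 5.

Step 4
Reactants: 5 rac-N-[3-cyano-3-(3,4-dimethoxyphenyl)propyl]-N-methylacetamide
Product: 6 rac-N-[3-(3,4-dimethoxyphenyl)-4-oxobutyl]-N-methylacetamide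
Conditions: Raney Ni, NaH2PO2·H2O, pyridine/AcOH/H2O (2:1:1), 40–45 °C
Reagents that add atoms: water, O
Why: Partial reduction of the nitrile by Raney nickel/hypophosphite transfer hydrogenation stops at the aldimine, which is hydrolysed in the aqueous acetic acid medium, and the tertiary amide and aryl ethers are inert to this reagent, which a hydride such as i-Bu2AlH would not guarantee.

Step 5
Reactants: 6 rac-N-[3-(3,4-dimethoxyphenyl)-4-oxobutyl]-N-methylacetamide; 7 methyl vinyl ketone
Product: 9 N-[2-[(1S)-1-(3,4-dimethoxyphenyl)-4-oxocyclohex-2-en-1-yl]ethyl]-N-methylacetamide, via Michael adduct 8 (not isolated)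
Conditions: 7 (2 equiv), N-[(4-dodecylphenyl)sulfonyl]pyrrolidine-2-carboxamide (20 mol %, the antipode that gives (S)-9), BnNH2 (1 equiv), 4 Å MS, ClCH2CH2Cl, rt
Reagents that add atoms: none
Why: Amine-catalysed asymmetric Robinson annulation, in which the α-branched aldehyde reacts as a trisubstituted enamine in a Michael addition to 7, the chiral sulfonamide catalyst selects the enamine face and thereby sets the quaternary stereocentre from the racemic, equilibrating aldehyde, and keto aldehyde 8 closes by intramolecular aldol condensation.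

Step 6
Reactants: 9 N-[2-[(1S)-1-(3,4-dimethoxyphenyl)-4-oxocyclohex-2-en-1-yl]ethyl]-N-methylacetamide
Product: 11 N-[2-[(1R,3Z)-1-(3,4-dimethoxyphenyl)-3-(hydroxymethylidene)-4-oxocyclohexyl]ethyl]-N-methylacetamide, via lithium enolate 10 (not isolated)
Conditions: LiBH(sec-Bu)3 (1.05 equiv), THF, −78 °C; then HCO2CH2CF3 (1.5 equiv), −78 °C; 1 M HCl quench at −78 °C; product extracted into cold 0.5 M NaOH and re-acidified
Reagents that add atoms: 2,2,2-trifluoroethyl formate, O=COCC(F)(F)F
Why: Conjugate hydride delivery by the bulky trialkylborohydride to the β-unsubstituted enone gives the enolate on the side of the former alkene only, and Claisen-type C-formylation of this kinetic enolate by the activated formate is fast at −78 °C, before proton transfer could move the enolate across the carbonyl of what is otherwise an achiral ketone; no new stereocentre arises and the quaternary centre is untouched.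

Step 7
Reactants: 11 N-[2-[(1R,3Z)-1-(3,4-dimethoxyphenyl)-3-(hydroxymethylidene)-4-oxocyclohexyl]ethyl]-N-methylacetamide; 12 ethylene
Product: 14 N-[2-[(1R)-1-(3,4-dimethoxyphenyl)-4-oxo-3-(3-oxopropyl)cyclohexyl]ethyl]-N-methylacetamide (both epimers at C3), via spiro-cyclobutanol 13 (not isolated)
Conditions: 12 (bubbled through throughout), hν (300 nm lamps, Pyrex), CH2Cl2 (0.01–0.02 M), −20 °C; then rt; concentrated and used crude
Reagents that add atoms: none
Why: Light near 300 nm is absorbed by the hydrogen-bonded enol–ketone chromophore of 11 and hardly by the dimethoxyphenyl ring; the excited enol C=C adds to ethylene through a 1,4-biradical that collapses to spiro-cyclobutanol 13, and this strained β-hydroxy ketone opens by retro-aldol cleavage of the bond between the spiro carbon and the carbinol carbon to leave a 3-oxopropyl arm on the ketone α-carbon. The closest known reaction type is the de Mayo reaction of an enolised 1,3-dicarbonyl compound with an alkene, here a 2-(hydroxymethylene) ketone with ethylene. The only ring closed is the transient cyclobutane, formed by stepwise [2+2] addition (first bond to the excited enol, then radical recombination) and reopened in the same flask, so no ring persists. No lasting stereocentre is made, since the spiro and carbinol centres of 13 vanish on opening and the α-carbon of 14 is an epimer mixture that becomes the aromatic C4a. The step needs site selectivity and selective excitation: the first is fixed by the position of the hydroxymethylene group installed in step 6, the second by the Pyrex-filtered light, ethylene is symmetric so no regiochemical question arises, and the quaternary centre is three bonds from the chromophore and is not affected.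

Step 8
Reactants: 14 N-[2-[(1R)-1-(3,4-dimethoxyphenyl)-4-oxo-3-(3-oxopropyl)cyclohexyl]ethyl]-N-methylacetamide (both epimers at C3)
Product: 16 N-[2-[(6R)-6-(3,4-dimethoxyphenyl)-5,6,7,8-tetrahydroquinolin-6-yl]ethyl]-N-methylacetamide, via aldoxime 15 (not isolated)
Conditions: NH2OH·HCl (1.5 equiv), EtOH, reflux; basic work-up
Reagents that add atoms: hydroxylamine hydrochloride, NO.Cl
Why: Pyridine synthesis from a 1,5-dicarbonyl compound and hydroxylamine, in which the aldoxime nitrogen condenses with the ketone and the N-hydroxy dihydropyridine aromatises by loss of water, so no oxidant is needed, both C3 epimers converge, and the quaternary centre, which is not enolisable, is retained.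

Compound list
1 | 2-(methylamino)ethanol | CNCCO | starting material
2 | 2-chloro-N-methylethan-1-amine hydrochloride | CNCCCl.Cl | intermediate
3 | N-(2-chloroethyl)-N-methylacetamide | CC(=O)N(C)CCCl | intermediate
4 | (3,4-dimethoxyphenyl)acetonitrile | N#CCc1ccc(OC)c(OC)c1 | starting material
5 | rac-N-[3-cyano-3-(3,4-dimethoxyphenyl)propyl]-N-methylacetamide | COc1ccc(C(C#N)CCN(C)C(C)=O)cc1OC | intermediate
6 | rac-N-[3-(3,4-dimethoxyphenyl)-4-oxobutyl]-N-methylacetamide | COc1ccc(C(C=O)CCN(C)C(C)=O)cc1OC | intermediate
7 | methyl vinyl ketone (but-3-en-2-one) | CC(=O)C=C | starting material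
8 | N-[(3R)-3-(3,4-dimethoxyphenyl)-3-formyl-6-oxoheptyl]-N-methylacetamide (Michael adduct) | COc1ccc([C@](C=O)(CCN(C)C(C)=O)CCC(C)=O)cc1OC | intermediate (not isolated)
9 | N-[2-[(1S)-1-(3,4-dimethoxyphenyl)-4-oxocyclohex-2-en-1-yl]ethyl]-N-methylacetamide | COc1ccc([C@]2(CCN(C)C(C)=O)CCC(=O)C=C2)cc1OC | intermediate
10 | lithium (4R)-4-[2-[acetyl(methyl)amino]ethyl]-4-(3,4-dimethoxyphenyl)cyclohex-1-en-1-olate | COc1ccc([C@]2(CCN(C)C(C)=O)CCC([O-])=CC2)cc1OC.[Li+] | intermediate (not isolated)
11 | N-[2-[(1R,3Z)-1-(3,4-dimethoxyphenyl)-3-(hydroxymethylidene)-4-oxocyclohexyl]ethyl]-N-methylacetamide | COc1ccc([C@]2(CCN(C)C(C)=O)CCC(=O)/C(=C\O)C2)cc1OC | intermediate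
12 | ethylene | C=C | starting material
13 | N-[2-[(8R)-8-(3,4-dimethoxyphenyl)-1-hydroxy-5-oxospiro[3.5]nonan-8-yl]ethyl]-N-methylacetamide (mixture at C1 and C4) | COc1ccc([C@]2(CCN(C)C(C)=O)CCC(=O)C3(CCC3O)C2)cc1OC | intermediate (not isolated)
14 | N-[2-[(1R)-1-(3,4-dimethoxyphenyl)-4-oxo-3-(3-oxopropyl)cyclohexyl]ethyl]-N-methylacetamide (both epimers at C3) | COc1ccc([C@]2(CCN(C)C(C)=O)CCC(=O)C(CCC=O)C2)cc1OC | intermediate
15 | N-[2-[(1R)-1-(3,4-dimethoxyphenyl)-3-[3-(hydroxyimino)propyl]-4-oxocyclohexyl]ethyl]-N-methylacetamide (aldoxime) | COc1ccc([C@]2(CCN(C)C(C)=O)CCC(=O)C(CCC=NO)C2)cc1OC | intermediate (not isolated)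
16 | N-[2-[(6R)-6-(3,4-dimethoxyphenyl)-5,6,7,8-tetrahydroquinolin-6-yl]ethyl]-N-methylacetamide | COc1ccc([C@]2(CCN(C)C(C)=O)CCc3ncccc3C2)cc1OC | target

Total step count: 8. Longest linear sequence: 8 steps (1 to 16; 4, 7 and 12 enter as purchased materials).

Steps most likely to fail

Step 7. The photoaddition may be inefficient because ethylene is dilute and the chelated enol can deactivate by internal proton transfer. The aldehyde product may also suffer secondary photolysis (Norrish-type cleavage) or intramolecular aldol closure on handling. The fallback sets out from 11 and comes back at 14, forming the same C–C bond at the same α-carbon thermally. Triethylamine-catalysed Michael addition of β-keto aldehyde 11 to acrolein (THF, 0 °C) should give N-[2-[(1R)-1-(3,4-dimethoxyphenyl)-3-formyl-4-oxo-3-(3-oxopropyl)cyclohexyl]ethyl]-N-methylacetamide F1. Mild retro-Claisen deformylation (K2CO3, aqueous MeOH, 0 °C) then gives 14, which is taken at once into step 8.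

Step 6. Hydride may attack the carbonyl instead of the β-carbon, which is flanked by the quaternary centre. Proton transfer between enolate and product may also return achiral ketone, lowering yield or enantiopurity. The fallback sets out from 9 and comes back at 11. RhCl(PPh3)3-catalysed 1,4-hydrosilylation with Et3SiH (PhMe, 50 °C) should give the regiodefined silyl enol ether N-[2-[(1R)-1-(3,4-dimethoxyphenyl)-4-(triethylsilyloxy)cyclohex-3-en-1-yl]ethyl]-N-methylacetamide F2. Mukaiyama-type formylation with HC(OMe)3 and TiCl4 (CH2Cl2, −78 °C), which needs no free enolate, should give the β-keto acetal N-[2-[(1R)-3-(dimethoxymethyl)-1-(3,4-dimethoxyphenyl)-4-oxocyclohexyl]ethyl]-N-methylacetamide F3. Hydrolysis with 1 M HCl in THF releases 11.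

Step 5. The hindered enamine may add sluggishly, or with poor facial selectivity, so that the only stereocentre is set with insufficient enantiopurity. The fallback sets out from 6 and comes back at lithium enolate 10, which is formylated as in step 6. A base-mediated Robinson annulation without chiral control (7, KOH cat., MeOH, 0 °C to rt) gives rac-N-[2-[1-(3,4-dimethoxyphenyl)-4-oxocyclohex-2-en-1-yl]ethyl]-N-methylacetamide F4. Hydrogenation (H2, Pd/C, EtOAc) gives the achiral ketone N-[2-[1-(3,4-dimethoxyphenyl)-4-oxocyclohexyl]ethyl]-N-methylacetamide F5. Enantiotopic deprotonation with lithium (R,R)- or (S,S)-bis(1-phenylethyl)amide, with LiCl and Me3SiCl present (THF, −100 °C), gives N-[2-[(1R)-1-(3,4-dimethoxyphenyl)-4-(trimethylsilyloxy)cyclohex-3-en-1-yl]ethyl]-N-methylacetamide F6. MeLi (THF, 0 °C) converts F6 into 10.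

Further compounds
F1 | step 7 | N-[2-[(1R)-1-(3,4-dimethoxyphenyl)-3-formyl-4-oxo-3-(3-oxopropyl)cyclohexyl]ethyl]-N-methylacetamide (mixture at C3) | COc1ccc([C@]2(CCN(C)C(C)=O)CCC(=O)C(C=O)(CCC=O)C2)cc1OC
F2 | step 6 | N-[2-[(1R)-1-(3,4-dimethoxyphenyl)-4-(triethylsilyloxy)cyclohex-3-en-1-yl]ethyl]-N-methylacetamide | COc1ccc([C@]2(CCN(C)C(C)=O)CCC(O[Si](CC)(CC)CC)=CC2)cc1OC
F3 | step 6 | N-[2-[(1R)-3-(dimethoxymethyl)-1-(3,4-dimethoxyphenyl)-4-oxocyclohexyl]ethyl]-N-methylacetamide (mixture at C3) | COc1ccc([C@]2(CCN(C)C(C)=O)CCC(=O)C(C(OC)OC)C2)cc1OC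
F4 | step 5 | rac-N-[2-[1-(3,4-dimethoxyphenyl)-4-oxocyclohex-2-en-1-yl]ethyl]-N-methylacetamide | COc1ccc(C2(CCN(C)C(C)=O)CCC(=O)C=C2)cc1OC
F5 | step 5 | N-[2-[1-(3,4-dimethoxyphenyl)-4-oxocyclohexyl]ethyl]-N-methylacetamide | COc1ccc(C2(CCN(C)C(C)=O)CCC(=O)CC2)cc1OC
F6 | step 5 | N-[2-[(1R)-1-(3,4-dimethoxyphenyl)-4-(trimethylsilyloxy)cyclohex-3-en-1-yl]ethyl]-N-methylacetamide | COc1ccc([C@]2(CCN(C)C(C)=O)CCC(O[Si](C)(C)C)=CC2)cc1OC
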